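The readings were computed from invented constants; scatter was added.

A chain stays counted once begun, living or dead, so if one initiator molecule begins one chain, chains begun plus initiator left equals the initiator charged.

in all of them: initiator 50 mM

|  | free monomer | remark | time |
|---|---|---|---|
| beta | 1.3 M | run made earlier |  |
| eta | 3 M | run made earlier |  |
| flask | 2.0 M |  | 5.0 min |

- beta (time / min: monomer in chains / %, free monomer / %): 0.417: 20.2, 78.1; 0.667: 42.2, 58.0; 1.00: 64.0, 35.5; 2.00: 91.0, 7.4; 3.00: 96.6, 2.3; 5.00: 96.9, 1.3
- eta (time / min: monomer in chains / %, free monomer / %): 0.417: 37.3, 62.6; 0.667: 61.7, 37.2; 1.00: 79.5, 19.5; 2.00: 93.6, 5.0; 3.00: 96.2, 2.9; 5.00: 97.7, 2.6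

(each reading ± 0.5 percentage points)

1. average number of monomer units in a chain (chains begun, living or dead) at 5.0 min
2. part of the free monomer that has reacted at 5.0 min

- the average divides the monomer in chains by the number of chains begun, living and dead together
- the earlier runs do not show the number of chains; that part of a forecast is a guess

The bench rule takes free monomer charged over initiator charged. For the flask that is 40.0, or 1.60 in powers of ten. I carried this logarithm of the charge ratio, and with the balance above the average becomes a sum:

log dp = log(charge ratio) + log(share of charged monomer in chains) − log(share of initiator spent)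

The rule takes the last share as whole. With the chain share of the beta run at 5.00 min, it gives for the flask:

1.60 − 0.0137 = 1.59, so dp = 38.6

The beta run shows the border of this rule. A steady number of living ends gives a steady climb of ln(charge/free monomer left), the pseudo-first-order picture. In the beta run the readings give a climb of 0.593 min⁻¹ up to 0.417 min, but a faster one of 1.57 min⁻¹ from 1.00 min to 2.00 min, a ratio of 2.65 as read. So I took the spent share as possibly below whole, and 38.6 as a floor for the flask, with the height above it unseen in the runs. For c, I expected a value between 97.4% and 98.7%, the two runs at 5.00 min.

The forecast gave dp 44 (range 37 to 60) and c 98.2% (range 97.4% to 98.9%), with the words “Slow initiation suggests incomplete efficiency”.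

The flask gave dp 80.3 and c 98.7%.

    free monomer + initiator → living end + monomer in chains (k = 0.00660 M⁻¹ s⁻¹)
    free monomer + living end → monomer in chains + living end, rate k2*[living end]*[free monomer] (k = 1.90 M⁻¹ s⁻¹)
    living end + monomer in chains → dead end (k = 0.00660 M⁻¹ s⁻¹)

In the flask free monomer was the limiting reagent, with less of its charge left, 1.3%, than the 51% of its own charge left of the initiator. The same sum for the flask, with 48.6% of its initiator spent, reads:

1.60 + 0.303 = 1.90, so dp = 80.3

The neighbour flask, charged with 0.12 M of initiator, has a charge ratio of 16.7. It kept 68% of its initiator and had 98.0% of its charged free monomer in chains: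

1.22 + 0.486 = 1.71

The neighbour flask gave dp 50.9.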